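The eleven-membered carbocycle (C1 = carbinol carbon, C3=C4 the trisubstituted alkene, C7 the methylidene carbon) is closed across its only CH2–CH2 bond, C5–C6. With C7 at the ketone level, C6 is an enolate carbon and C5 the terminus of the C3=C4–C5 allyl unit, so the ring is an α-allyl ketone, the product of a decarboxylative allylation. The precursor is therefore a 13-membered β-keto lactone in which O–C(=O) bridges C5 and C6: zerovalent palladium ionises the allylic ester, CO2 is lost, and the enolate recloses on C5 (13→11 ring contraction). Acylketene macrolactonisation supplies the lactone; methylenation and acylation with isovanillic acid finish.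

Key step: step 9

Remark: ring locants are those of (1S,3E,8E)-3,10,10-trimethyl-7-methylidenecycloundeca-3,8-dien-1-ol. Phosphonate 12 and the protected acid 21 are assumed to be prepared rather than bought.

Step 1
Reactants: 1 2-methylpropanenitrile (isobutyronitrile); 2 (R)-epichlorohydrin [(2R)-2-(chloromethyl)oxirane]
Product: 4 2,2-dimethyl-3-[(2R)-oxiran-2-yl]propanenitrile, via chlorohydrin lithium alkoxide 3 (not isolated)
Conditions: LiN(iPr)2, THF, −78 °C; then 2, −78 °C → rt
Reagents that add atoms: none
Why: The lithiated nitrile opens the epoxide of 2 at its CH2 terminus and alkoxide 3 then displaces chloride on warming (nitrile α-alkylation followed by intramolecular Williamson closure), so the C–O stereocenter of 2 is never touched and becomes the future carbinol center.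

Step 2
Reactants: 4 2,2-dimethyl-3-[(2R)-oxiran-2-yl]propanenitrile
Product: 5 (4S)-4-hydroxy-2,2-dimethylhept-6-ynenitrile
Conditions: LiC≡CH·H2NCH2CH2NH2, DMSO, 0 °C → rt; then H2O
Reagents that add atoms: lithium acetylide ethylenediamine complex, [Li+].[C-]#C.NCCN
Why: SN2 opening of the terminal epoxide at its unsubstituted carbon by acetylide (epoxide alkynylation) leaves the stereocenter untouched, and the α-quaternary nitrile has no acidic hydrogen and is hindered towards addition.

Step 3
Reactants: 5 (4S)-4-hydroxy-2,2-dimethylhept-6-ynenitrile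
Product: 6 (4S)-4-[(tert-butyldimethylsilyl)oxy]-2,2-dimethylhept-6-ynenitrile
Conditions: TBSCl, imidazole, DMF, rt
Reagents that add atoms: tert-butyldimethylsilyl chloride, CC(C)(C)[Si](C)(C)Cl
Why: Silyl ether formation protects the secondary alcohol against the aluminium reagents, the olefination base and the acylketene of the later steps.

Step 4
Reactants: 6 (4S)-4-[(tert-butyldimethylsilyl)oxy]-2,2-dimethylhept-6-ynenitrile
Product: 8 methyl (2E,5S)-5-[(tert-butyldimethylsilyl)oxy]-7-cyano-3,7-dimethyloct-2-enoate, via alkenyldimethylalane 7 (not isolated)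
Conditions: AlMe3 (3 equiv), Cp2ZrCl2 (0.25 equiv), CH2Cl2, 0 °C → rt; then ClCO2Me, 0 °C → rt
Reagents that add atoms: trimethylaluminium, C[Al](C)C; methyl chloroformate, COC(=O)Cl
Why: Negishi zirconium-catalysed carboalumination adds methyl and aluminium syn across the terminal alkyne with methyl on the internal carbon, and acylation of alkenylalane 7 by the chloroformate proceeds with retention, which fixes the E trisubstituted alkene.

Step 5
Reactants: 8 methyl (2E,5S)-5-[(tert-butyldimethylsilyl)oxy]-7-cyano-3,7-dimethyloct-2-enoate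
Product: 10 (4S,6E)-4-[(tert-butyldimethylsilyl)oxy]-8-hydroxy-2,2,6-trimethyloct-6-enal, via hydroxy aldimine 9 (not isolated)
Conditions: iBu2AlH (4 equiv), CH2Cl2, −78 → 0 °C; then aq. KNaC4H4O6, rt
Reagents that add atoms: water, O
Why: iBu2AlH reduces the enoate 1,2 to the allylic alcohol and stops at the N-aluminio imine with the hindered nitrile, and hydrolysis of aldimine 9 on work-up releases the non-enolisable aldehyde (hydride reduction of ester and nitrile).

Step 6
Reactants: 11 2,2,6-trimethyl-4H-1,3-dioxin-4-one
Product: 12 diethyl [(2,2-dimethyl-4-oxo-4H-1,3-dioxin-6-yl)methyl]phosphonate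
Conditions: LiN(iPr)2 (2.1 equiv), THF, −78 °C; ClP(O)(OEt)2, −78 → 0 °C; then H2O
Reagents that add atoms: diethyl chlorophosphate, CCOP(=O)(Cl)OCC
Why: γ-Deprotonation gives the vinylogous enolate, which is phosphorylated at the exocyclic carbon while the second equivalent of base takes up the more acidic product (C-phosphorylation of a dienolate).

Step 7
Reactants: 10 (4S,6E)-4-[(tert-butyldimethylsilyl)oxy]-8-hydroxy-2,2,6-trimethyloct-6-enal; 12 diethyl [(2,2-dimethyl-4-oxo-4H-1,3-dioxin-6-yl)methyl]phosphonate
Product: 13 6-[(1E,5S,7E)-5-[(tert-butyldimethylsilyl)oxy]-9-hydroxy-3,3,7-trimethylnona-1,7-dien-1-yl]-2,2-dimethyl-4H-1,3-dioxin-4-one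
Conditions: 12 (1.2 equiv), KN(SiMe3)2 (1.15 equiv), THF, −78 °C; then 10, −78 °C → rt
Reagents that add atoms: none
Why: Horner–Wadsworth–Emmons olefination of the non-enolisable α-quaternary aldehyde with the stabilised phosphonate anion should give the E alkene, and with no excess base the free allylic alcohol stays protonated.

Step 8
Reactants: 13 6-[(1E,5S,7E)-5-[(tert-butyldimethylsilyl)oxy]-9-hydroxy-3,3,7-trimethylnona-1,7-dien-1-yl]-2,2-dimethyl-4H-1,3-dioxin-4-one
Product: 15 (5E,9S,11E)-9-[(tert-butyldimethylsilyl)oxy]-7,7,11-trimethyl-1-oxacyclotrideca-5,11-diene-2,4-dione, via acylketene 14 (not isolated)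
Conditions: PhMe, 110 °C, syringe-pump addition to 0.5 mM
Reagents that add atoms: none
Why: Thermal retro-[4+2] cleavage of the dioxinone expels acetone and acylketene 14 is trapped by the primary allylic alcohol at high dilution (acylketene macrolactonisation), which closes the 13-membered β-keto lactone without base or activating agent.

Step 9
Reactants: 15 (5E,9S,11E)-9-[(tert-butyldimethylsilyl)oxy]-7,7,11-trimethyl-1-oxacyclotrideca-5,11-diene-2,4-dione
Product: 16 (2E,6S,8E)-6-[(tert-butyldimethylsilyl)oxy]-4,4,8-trimethylcycloundeca-2,8-dien-1-one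
Conditions: Pd(PPh3)4 (10 mol%), degassed THF, 2 mM, 25 → 50 °C
Reagents that add atoms: none
Why: Zerovalent palladium ionises the allylic C–O bond of the lactone to a π-allyl complex of divalent palladium and a tethered β-keto carboxylate, loss of CO2 gives the cross-conjugated enolate, and its α-carbon attacks the CH2 terminus of the π-allyl unit. The closest known reaction type is the Tsuji decarboxylative allylation of allyl β-keto esters (the palladium-catalysed Carroll rearrangement), run here within a ring, together with Tsuji–Trost π-allyl macrocyclisation. The eleven-membered carbocycle is closed by C–C bond formation at the distal allyl terminus so that all three allyl carbons end up in the ring, a net 13→11 ring contraction with extrusion of CO2, whereas closure at the methyl-bearing terminus would give a nine-membered ring with a quaternary carbon and is disfavoured. No stereocenter is formed, the silyloxy-bearing center is remote from the reacting atoms, and the E geometry of the trisubstituted alkene should be kept because the syn π-allyl complex can only isomerise through a σ-complex at its tertiary carbon. The step needs C-allylation within the same molecule to beat oligomerisation, O-allylation, enolate protonation with diene formation, and Michael addition; these are countered by high dilution, by the enolate being generated regiospecifically at the carbon that carried the carboxylate and within bonding distance of the allyl terminus it has just left, and by the quaternary carbon that shields the β-position of the enone.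

Step 10
Reactants: 16 (2E,6S,8E)-6-[(tert-butyldimethylsilyl)oxy]-4,4,8-trimethylcycloundeca-2,8-dien-1-one
Product: 17 tert-butyldimethyl{[(1S,3E,8E)-3,10,10-trimethyl-7-methylidenecycloundeca-3,8-dien-1-yl]oxy}silane
Conditions: Ph3PCH3Br, KOtBu, THF, 0 °C → rt
Reagents that add atoms: methyltriphenylphosphonium bromide, C[P+](c1ccccc1)(c1ccccc1)c1ccccc1.[Br-]
Why: Wittig methylenation with the unstabilised ylide adds 1,2 to the cross-conjugated ketone and turns it into the exocyclic methylene of the 1,3-diene without touching the silyl ether.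

Step 11
Reactants: 17 tert-butyldimethyl{[(1S,3E,8E)-3,10,10-trimethyl-7-methylidenecycloundeca-3,8-dien-1-yl]oxy}silane
Product: 18 (1S,3E,8E)-3,10,10-trimethyl-7-methylidenecycloundeca-3,8-dien-1-ol
Conditions: Bu4NF, THF, rt
Reagents that add atoms: none
Why: Fluoride cleaves the Si–O bond (silyl ether deprotection) and leaves the diene, the trisubstituted alkene and the carbinol configuration unchanged.

Step 12
Reactants: 19 3-hydroxy-4-methoxybenzoic acid (isovanillic acid)
Product: 21 3-[(tert-butyldimethylsilyl)oxy]-4-methoxybenzoic acid, via silyl ester 20 (not isolated)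
Conditions: TBSCl (2.5 equiv), imidazole, DMF, rt; then AcOH/THF/H2O, rt
Reagents that add atoms: tert-butyldimethylsilyl chloride, CC(C)(C)[Si](C)(C)Cl
Why: Exhaustive silylation followed by selective hydrolysis of the labile silyl ester (silyl protection of a phenol) masks the phenol so that it cannot compete as a nucleophile in the esterification.

Step 13
Reactants: 18 (1S,3E,8E)-3,10,10-trimethyl-7-methylidenecycloundeca-3,8-dien-1-ol; 21 3-[(tert-butyldimethylsilyl)oxy]-4-methoxybenzoic acid
Product: 22 (1S,3E,8E)-3,10,10-trimethyl-7-methylidenecycloundeca-3,8-dien-1-yl 3-[(tert-butyldimethylsilyl)oxy]-4-methoxybenzoate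
Conditions: DCC, DMAP (0.3 equiv), CH2Cl2, 0 °C → rt
Reagents that add atoms: none
Why: Steglich esterification acylates the secondary alcohol at oxygen, so the C–O bond and the S configuration of the carbinol carbon are retained.

Step 14
Reactants: 22 (1S,3E,8E)-3,10,10-trimethyl-7-methylidenecycloundeca-3,8-dien-1-yl 3-[(tert-butyldimethylsilyl)oxy]-4-methoxybenzoate
Product: 23 (1S,3E,8E)-3,10,10-trimethyl-7-methylidenecycloundeca-3,8-dien-1-yl 3-hydroxy-4-methoxybenzoate
Conditions: Bu4NF, AcOH (1:1), THF, 0 °C
Reagents that add atoms: none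
Why: Buffered fluoride removes the aryl silyl ether (silyl ether deprotection) far faster than it could attack the secondary benzoate, which should release the free phenol of the target.

Compound list
1 | 2-methylpropanenitrile (isobutyronitrile) | CC(C)C#N | starting material
2 | (R)-epichlorohydrin, (2R)-2-(chloromethyl)oxirane | ClC[C@H]1CO1 | starting material
3 | lithium (2R)-1-chloro-4-cyano-4-methylpentan-2-olate | N#CC(C)(C)C[C@@H]([O-])CCl.[Li+] | intermediate
4 | 2,2-dimethyl-3-[(2R)-oxiran-2-yl]propanenitrile | N#CC(C)(C)C[C@@H]1CO1 | intermediate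
5 | (4S)-4-hydroxy-2,2-dimethylhept-6-ynenitrile | N#CC(C)(C)C[C@@H](O)CC#C | intermediate
6 | (4S)-4-[(tert-butyldimethylsilyl)oxy]-2,2-dimethylhept-6-ynenitrile | N#CC(C)(C)C[C@@H](O[Si](C)(C)C(C)(C)C)CC#C | intermediate
7 | [(1E,4R)-4-[(tert-butyldimethylsilyl)oxy]-6-cyano-2,6-dimethylhept-1-en-1-yl]dimethylalane (same spatial arrangement as 6; the descriptor changes because aluminium raises the priority of the alkenyl branch) | N#CC(C)(C)C[C@@H](O[Si](C)(C)C(C)(C)C)C/C(C)=C/[Al](C)C | intermediate
8 | methyl (2E,5S)-5-[(tert-butyldimethylsilyl)oxy]-7-cyano-3,7-dimethyloct-2-enoate | N#CC(C)(C)C[C@@H](O[Si](C)(C)C(C)(C)C)C/C(C)=C/C(=O)OC | intermediate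
9 | (2E,5S)-5-[(tert-butyldimethylsilyl)oxy]-8-imino-3,7,7-trimethyloct-2-en-1-ol | N=CC(C)(C)C[C@@H](O[Si](C)(C)C(C)(C)C)C/C(C)=C/CO | intermediate
10 | (4S,6E)-4-[(tert-butyldimethylsilyl)oxy]-8-hydroxy-2,2,6-trimethyloct-6-enal | O=CC(C)(C)C[C@@H](O[Si](C)(C)C(C)(C)C)C/C(C)=C/CO | intermediate
11 | 2,2,6-trimethyl-4H-1,3-dioxin-4-one | CC1=CC(=O)OC(C)(C)O1 | starting material
12 | diethyl [(2,2-dimethyl-4-oxo-4H-1,3-dioxin-6-yl)methyl]phosphonate | CCOP(=O)(CC1=CC(=O)OC(C)(C)O1)OCC | intermediate
13 | 6-[(1E,5S,7E)-5-[(tert-butyldimethylsilyl)oxy]-9-hydroxy-3,3,7-trimethylnona-1,7-dien-1-yl]-2,2-dimethyl-4H-1,3-dioxin-4-one | O=C1C=C(/C=C/C(C)(C)C[C@@H](O[Si](C)(C)C(C)(C)C)C/C(C)=C/CO)OC(C)(C)O1 | intermediate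
14 | (4E,8S,10E)-8-[(tert-butyldimethylsilyl)oxy]-12-hydroxy-6,6,10-trimethyldodeca-1,4,10-triene-1,3-dione (acylketene) | O=C=CC(=O)/C=C/C(C)(C)C[C@@H](O[Si](C)(C)C(C)(C)C)C/C(C)=C/CO | intermediate
15 | (5E,9S,11E)-9-[(tert-butyldimethylsilyl)oxy]-7,7,11-trimethyl-1-oxacyclotrideca-5,11-diene-2,4-dione | O=C1/C=C/C(C)(C)C[C@@H](O[Si](C)(C)C(C)(C)C)C/C(C)=C/COC(=O)C1 | intermediate
16 | (2E,6S,8E)-6-[(tert-butyldimethylsilyl)oxy]-4,4,8-trimethylcycloundeca-2,8-dien-1-one | O=C1/C=C/C(C)(C)C[C@@H](O[Si](C)(C)C(C)(C)C)C/C(C)=C/CC1 | intermediate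
17 | tert-butyldimethyl{[(1S,3E,8E)-3,10,10-trimethyl-7-methylidenecycloundeca-3,8-dien-1-yl]oxy}silane | C=C1/C=C/C(C)(C)C[C@@H](O[Si](C)(C)C(C)(C)C)C/C(C)=C/CC1 | intermediate
18 | (1S,3E,8E)-3,10,10-trimethyl-7-methylidenecycloundeca-3,8-dien-1-ol | C=C1/C=C/C(C)(C)C[C@@H](O)C/C(C)=C/CC1 | intermediate
19 | 3-hydroxy-4-methoxybenzoic acid (isovanillic acid) | COc1ccc(C(=O)O)cc1O | starting material
20 | tert-butyldimethylsilyl 3-[(tert-butyldimethylsilyl)oxy]-4-methoxybenzoate | COc1ccc(C(=O)O[Si](C)(C)C(C)(C)C)cc1O[Si](C)(C)C(C)(C)C | intermediate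
21 | 3-[(tert-butyldimethylsilyl)oxy]-4-methoxybenzoic acid | COc1ccc(C(=O)O)cc1O[Si](C)(C)C(C)(C)C | intermediate
22 | (1S,3E,8E)-3,10,10-trimethyl-7-methylidenecycloundeca-3,8-dien-1-yl 3-[(tert-butyldimethylsilyl)oxy]-4-methoxybenzoate | C=C1/C=C/C(C)(C)C[C@@H](OC(=O)c2ccc(OC)c(O[Si](C)(C)C(C)(C)C)c2)C/C(C)=C/CC1 | intermediate
23 | (1S,3E,8E)-3,10,10-trimethyl-7-methylidenecycloundeca-3,8-dien-1-yl 3-hydroxy-4-methoxybenzoate | C=C1/C=C/C(C)(C)C[C@@H](OC(=O)c2ccc(OC)c(O)c2)C/C(C)=C/CC1 | target

Total step count: 14 (12 in the main line, plus step 6 for phosphonate 12 and step 12 for acid 21).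
Longest linear sequence: 12 steps (steps 1–5, 7–11, 13 and 14).

Steps most likely to fail

1. Step 9 (decarboxylative ring contraction). The risks are intermolecular allylation leading to oligomers, protonation of the enolate with β-hydride elimination at the π-allyl unit, O-allylation, and loss of alkene geometry by π–σ–π isomerisation. The fallback sets out from 13 and returns to the route at 16; it closes the same bond with a doubly stabilised nucleophile under classical Tsuji–Trost conditions. The allylic alcohol of 13 is converted with ClCO2Me and pyridine in CH2Cl2 into the allylic methyl carbonate F1. Thermolysis of F1 in PhMe at 110 °C in the presence of MeOH should trap the acylketene as the open-chain methyl β-keto ester F2. Pd(PPh3)4 in THF at high dilution then ionises the carbonate, the methoxide released deprotonates the β-keto ester, and the stabilised enolate closes the eleven-membered ring at the same CH2 terminus to give the cyclic β-keto ester F3. Krapcho dealkoxycarbonylation (LiCl, wet DMSO, 130 °C) should give ketone 16.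

2. Step 8 (acylketene macrolactonisation). The risks are intermolecular trapping of the acylketene to oligoesters and dimerisation of the acylketene before the chain folds. The fallback sets out from 10 (together with 12) and returns to the route at 15; the ester bond is made first between two molecules and the ring is closed by olefination. Heating 10 with 12 in PhMe at 110 °C should acylate the primary alcohol with the acylketene released from 12 and give the β-keto ester phosphonate F4. NaH (2.2 equiv) in THF at high dilution generates the dianion, whose phosphonate carbon should undergo intramolecular Horner–Wadsworth–Emmons olefination with the aldehyde to give macrolactone 15.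

3. Step 4 (carboalumination and acylation). The risks are stalling of the carbometalation because the nitrile binds the aluminium and zirconium reagents, and protonation of the alkenylalane before it is acylated. The fallback sets out from 6 and returns to the route at 8; the methyl group is introduced by conjugate addition–elimination instead. Deprotonation of 6 with LiN(iPr)2 in THF at −78 °C and acylation with ClCO2Me should give the ynoate F5. Anti addition of PhSH (cat. NaOMe, MeOH, 0 °C) should give the (Z)-β-phenylsulfanyl enoate F6. MeMgBr with CuBr·SMe2 in THF at −78 °C then replaces the sulfanyl group by methyl with retention of alkene geometry and should give 8.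

Further compounds
F1 | step 9 | (2E,5S,8E)-5-[(tert-butyldimethylsilyl)oxy]-9-(2,2-dimethyl-4-oxo-4H-1,3-dioxin-6-yl)-3,7,7-trimethylnona-2,8-dien-1-yl methyl carbonate | O=C1C=C(/C=C/C(C)(C)C[C@@H](O[Si](C)(C)C(C)(C)C)C/C(C)=C/COC(=O)OC)OC(C)(C)O1
F2 | step 9 | methyl (4E,8S,10E)-8-[(tert-butyldimethylsilyl)oxy]-12-[(methoxycarbonyl)oxy]-6,6,10-trimethyl-3-oxododeca-4,10-dienoate | COC(=O)CC(=O)/C=C/C(C)(C)C[C@@H](O[Si](C)(C)C(C)(C)C)C/C(C)=C/COC(=O)OC
F3 | step 9 | methyl (3E,7S,9E)-7-[(tert-butyldimethylsilyl)oxy]-5,5,9-trimethyl-2-oxocycloundeca-3,9-diene-1-carboxylate (either configuration at C1) | O=C1/C=C/C(C)(C)C[C@@H](O[Si](C)(C)C(C)(C)C)C/C(C)=C/CC1C(=O)OC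
F4 | step 8 | (2E,5S)-5-[(tert-butyldimethylsilyl)oxy]-3,7,7-trimethyl-8-oxooct-2-en-1-yl 4-(diethoxyphosphoryl)-3-oxobutanoate | O=CC(C)(C)C[C@@H](O[Si](C)(C)C(C)(C)C)C/C(C)=C/COC(=O)CC(=O)CP(=O)(OCC)OCC
F5 | step 4 | methyl (5S)-5-[(tert-butyldimethylsilyl)oxy]-7-cyano-7-methyloct-2-ynoate | N#CC(C)(C)C[C@@H](O[Si](C)(C)C(C)(C)C)CC#CC(=O)OC
F6 | step 4 | methyl (2Z,5R)-5-[(tert-butyldimethylsilyl)oxy]-7-cyano-7-methyl-3-(phenylsulfanyl)oct-2-enoate (same spatial arrangement as 6) | N#CC(C)(C)C[C@@H](O[Si](C)(C)C(C)(C)C)C/C(Sc1ccccc1)=C/C(=O)OC
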